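The ring is made by cutting ring bond C5–C6 of the resorcinol. This unfolds the ring into one linear polyketide chain, because the oxygens on ring C1, ring C3 and side-chain C2′, together with C5 as a former carbonyl carbon, sit on alternate carbons. In one operation, a base-mediated intramolecular aldol condensation of the C2 methylene onto the C7 ketone of a 3,5,7-triketo ester closes the six-membered ring and aromatises it to a β-resorcylate. The precursor is methyl 8-(2-henicosyl-1,3-dioxolan-2-yl)-3,5,7-trioxooctanoate, with the C2′ ketone masked as a dioxolane, assembled from docosanoic acid, Meldrum's acid and methyl 3,5-dioxohexanoate. Ester hydrolysis with decarboxylation and ketal cleavage complete the route.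

Key step: step 4

Remark: the target has no stereocentre, so it is a single achiral compound and no step has to control configuration; locants C1–C9 for 7 run from the ester carbonyl (C1) to the ketal carbon (C9), and polycarbonyl compounds are written as keto tautomers.

Step 1
Reactants: 1 docosanoic acid; 2 Meldrum's acid (2,2-dimethyl-1,3-dioxane-4,6-dione)
Product: 4 N-methoxy-N-methyl-3-oxotetracosanamide, via acyl Meldrum's acid 3 (not isolated)
Conditions: DCC, DMAP, CH2Cl2, 0 °C → rt; filter, aq. KHSO4 wash, evaporate; then MeNH(OMe)·HCl, Et3N, toluene, 90 °C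
Reagents that add atoms: N,O-dimethylhydroxylamine hydrochloride, CNOC.Cl
Why: Carbodiimide-mediated C-acylation of Meldrum's acid gives the enolic adduct 3, which on heating fragments (loss of acetone and CO2) to an acylketene that the liberated N,O-dimethylhydroxylamine traps as the β-keto Weinreb amide, the standard Meldrum's acid homologation of fatty acids to β-keto esters and amides.

Step 2
Reactants: 4 N-methoxy-N-methyl-3-oxotetracosanamide
Product: 5 2-(2-henicosyl-1,3-dioxolan-2-yl)-N-methoxy-N-methylacetamide
Conditions: HOCH2CH2OH (5 equiv), p-TsOH·H2O (cat.), toluene, reflux, Dean–Stark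
Reagents that add atoms: ethylene glycol, OCCO
Why: Acid-catalysed ketalisation with azeotropic removal of water should convert the C3 ketone, the only carbonyl electrophilic enough, into the dioxolane while the N-methoxy-N-methylamide stays untouched, as in the routine ketalisation of acetoacetic acid derivatives.

Step 3
Reactants: 5 2-(2-henicosyl-1,3-dioxolan-2-yl)-N-methoxy-N-methylacetamide; 6 methyl 3,5-dioxohexanoate
Product: 7 methyl 8-(2-henicosyl-1,3-dioxolan-2-yl)-3,5,7-trioxooctanoate
Conditions: 6, LDA (3.1 equiv), THF, −78 → 0 °C (trianion); then 5 (0.7 equiv), −78 → 0 °C; sat. aq. NH4Cl, 0 °C; used crude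
Reagents that add atoms: none
Why: Claisen-type C-acylation of a 1,3,5-tricarbonyl trianion at its terminal, least stabilised carbanion (C6) by a Weinreb amide should stop at the chelated tetrahedral adduct until the quench, which prevents over-addition and proton transfer from the more acidic product, while the weakly acidic amide α-CH2 resists the enolisation that would open the dioxolane by β-elimination.

Step 4
Reactants: 7 methyl 8-(2-henicosyl-1,3-dioxolan-2-yl)-3,5,7-trioxooctanoate
Product: 9 methyl 2,4-dihydroxy-6-[(2-henicosyl-1,3-dioxolan-2-yl)methyl]benzoate, via cyclic aldol adduct 8 (not isolated)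
Conditions: KOH (1 M aq.), THF/MeOH, 0 °C → rt, Ar; then aq. NaH2PO4 to pH 7
Reagents that add atoms: none
Why: Hydroxide converts 7 into its polyenolate, in which the C2 carbanion (between ester C1 and ketone C3) adds to the C7 carbonyl to give aldolate 8; E1cB loss of water and enolisation of the C3 and C5 carbonyls then form the benzene ring, which makes the sequence irreversible. The closest known reaction type is the biomimetic aldol cyclisation of 3,5,7-triketo esters to β-resorcylates in aqueous alkali. The ring closes in the 6-(enolendo)-exo-trig mode, with the C2=C3 enolate bond inside the new ring and the C7=O bond outside it. No stereocentre survives, because the carbinol and ester-bearing carbons of 8 both become sp2 ring atoms. The step needs the C2-to-C7 aldol to beat the C6-to-C1 Claisen closure and O-cyclisation to pyrones: as C2, C4 and C6 are all doubly activated, this rests on metal-free aqueous hydroxide (no magnesium chelate to activate the ester, which is also deactivated as part of the C1–C3 enolate) and on C7 being the least enolised ketone, since its outer neighbour C8 is only singly activated. The dioxolane at C9 blocks the competing foldings (C8 to C3 and C4 to C9) and, because C7 enolises towards C6 and not towards C8, it should not be expelled by β-elimination.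

Step 5
Reactants: 9 methyl 2,4-dihydroxy-6-[(2-henicosyl-1,3-dioxolan-2-yl)methyl]benzoate
Product: 11 5-[(2-henicosyl-1,3-dioxolan-2-yl)methyl]benzene-1,3-diol, via resorcylic acid 10 (not isolated)
Conditions: KOH, ethylene glycol/H2O (4:1), 120 °C, Ar; then NaH2PO4 to pH 7–8, 90 °C
Reagents that add atoms: none
Why: Saponification of the hindered ester (BAc2) gives the salt of 10, whose carboxyl-bearing ring carbon lies ortho and para to the two oxygens and is therefore readily ipso-protonated with loss of CO2 (protodecarboxylation typical of 2,4-dihydroxybenzoic acids), all in a medium in which the dioxolane is inert and no acid can unmask the ketone for lactonisation to an isocoumarin.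

Step 6
Reactants: 11 5-[(2-henicosyl-1,3-dioxolan-2-yl)methyl]benzene-1,3-diol
Product: 12 5-(2'-oxotricosyl)resorcinol [1-(3,5-dihydroxyphenyl)tricosan-2-one]
Conditions: 2 M aq. HCl, THF, 40 °C, Ar
Reagents that add atoms: water, O
Why: Acid-catalysed hydrolysis of the dialkyl ketone dioxolane via its oxocarbenium ion should release the C2′ ketone cleanly, since the carboxyl group is already gone (no isocoumarin possible) and the meta-placed phenols cannot add to the ketone.

Compound list

1 | docosanoic acid | CCCCCCCCCCCCCCCCCCCCCC(=O)O | starting material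
2 | Meldrum's acid (2,2-dimethyl-1,3-dioxane-4,6-dione) | CC1(C)OC(=O)CC(=O)O1 | starting material
3 | 5-(1-hydroxydocosylidene)-2,2-dimethyl-1,3-dioxane-4,6-dione (docosanoyl Meldrum's acid, enol form) | CCCCCCCCCCCCCCCCCCCCCC(O)=C1C(=O)OC(C)(C)OC1=O | intermediate (not isolated)
4 | N-methoxy-N-methyl-3-oxotetracosanamide | CCCCCCCCCCCCCCCCCCCCCC(=O)CC(=O)N(C)OC | intermediate
5 | 2-(2-henicosyl-1,3-dioxolan-2-yl)-N-methoxy-N-methylacetamide | CCCCCCCCCCCCCCCCCCCCCC1(CC(=O)N(C)OC)OCCO1 | intermediate
6 | methyl 3,5-dioxohexanoate | COC(=O)CC(=O)CC(C)=O | starting material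
7 | methyl 8-(2-henicosyl-1,3-dioxolan-2-yl)-3,5,7-trioxooctanoate | COC(=O)CC(=O)CC(=O)CC(=O)CC1(CCCCCCCCCCCCCCCCCCCCC)OCCO1 | intermediate
8 | methyl 2-[(2-henicosyl-1,3-dioxolan-2-yl)methyl]-2-hydroxy-4,6-dioxocyclohexane-1-carboxylate (transient mixture of stereoisomers, both centres lost on aromatisation) | COC(=O)C1C(=O)CC(=O)CC1(O)CC2(CCCCCCCCCCCCCCCCCCCCC)OCCO2 | intermediate (not isolated)
9 | methyl 2,4-dihydroxy-6-[(2-henicosyl-1,3-dioxolan-2-yl)methyl]benzoate | COC(=O)c1c(O)cc(O)cc1CC2(CCCCCCCCCCCCCCCCCCCCC)OCCO2 | intermediate
10 | 2,4-dihydroxy-6-[(2-henicosyl-1,3-dioxolan-2-yl)methyl]benzoic acid (present as its potassium salt) | OC(=O)c1c(O)cc(O)cc1CC2(CCCCCCCCCCCCCCCCCCCCC)OCCO2 | intermediate (not isolated)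
11 | 5-[(2-henicosyl-1,3-dioxolan-2-yl)methyl]benzene-1,3-diol | Oc1cc(O)cc(CC2(CCCCCCCCCCCCCCCCCCCCC)OCCO2)c1 | intermediate
12 | 5-(2'-oxotricosyl)resorcinol | CCCCCCCCCCCCCCCCCCCCCC(=O)Cc1cc(O)cc(O)c1 | target

Total step count: 6. Longest linear sequence: 6 steps (1 → 12); 2 and 6 enter this line directly.

Steps most likely to fail

1. Step 4 (key step). The chain may close in another mode (C-acylation of C6 by the ester, or O-cyclisation to a pyrone), the dioxolane may be opened by β-elimination before ring closure, or dehydration of the aldol adduct may stall. Fallback: the ring is no longer built but taken from an aromatic building block. It sets out from 1 and comes back to the route at 12. Activation of 1 with 1,1′-carbonyldiimidazole (CH2Cl2/THF) and addition of MeNH(OMe)·HCl should give N-methoxy-N-methyldocosanamide F1. Addition of 3,5-dimethoxybenzylmagnesium chloride (commercial solution, THF, 0 °C; Weinreb ketone synthesis) should give 1-(3,5-dimethoxyphenyl)tricosan-2-one F2. BBr3 in CH2Cl2 (−78 °C → rt) should then cleave both aryl methyl ethers to give 12.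

2. Step 3. Proton transfer from the amide α-CH2 to the strongly basic trianion may outrun addition and be followed by β-elimination that opens the dioxolane; trianion formation may also be incomplete, or the product may cyclise uncontrolled during work-up. Fallback: the C6–C7 bond is made by an aldol addition and the oxidation level is adjusted afterwards. It sets out from 5 and comes back at 7. Reduction of 5 with DIBAL-H (THF, −78 °C, Rochelle salt work-up) should give 2-(2-henicosyl-1,3-dioxolan-2-yl)acetaldehyde F3. Addition of the trianion of 6 (LDA, THF, −78 °C), which is fast for an aldehyde, should give racemic methyl 8-(2-henicosyl-1,3-dioxolan-2-yl)-7-hydroxy-3,5-dioxooctanoate F4. Oxidation of the secondary alcohol with IBX (EtOAc, 75 °C) should then give 7.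

3. Step 5. Hydrolysis of the hindered, phenoxide-deactivated ester may stall, or decarboxylation may remain incomplete in strong base, so that leftover acid meets acid later with loss of the ketal and lactonisation; the electron-rich dianion may also be oxidised in hot alkali. Fallback: the ketal is removed first and the feared lactonisation is used as the route, so that decarboxylation can be run at its optimal weakly acidic pH. It sets out from 9 and comes back at 12.
- Aqueous HCl in THF (50 °C) should give methyl 2,4-dihydroxy-6-(2-oxotricosyl)benzoate F5.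
- This should close with TsOH in refluxing toluene (acid-catalysed enol lactonisation) to 3-henicosyl-6,8-dihydroxy-1H-isochromen-1-one F6.
- KOH in aqueous ethanol (reflux, Ar) should open the enol lactone to the salt of 2,4-dihydroxy-6-(2-oxotricosyl)benzoic acid F7.
- Adjusting to pH 5 (AcOH/NaOAc) and heating to 90 °C should decarboxylate it to 12.

Further compounds

F1 | step 4 | N-methoxy-N-methyldocosanamide | CCCCCCCCCCCCCCCCCCCCCC(=O)N(C)OC
F2 | step 4 | 1-(3,5-dimethoxyphenyl)tricosan-2-one | CCCCCCCCCCCCCCCCCCCCCC(=O)Cc1cc(OC)cc(OC)c1
F3 | step 3 | 2-(2-henicosyl-1,3-dioxolan-2-yl)acetaldehyde | CCCCCCCCCCCCCCCCCCCCCC1(CC=O)OCCO1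
F4 | step 3 | methyl 8-(2-henicosyl-1,3-dioxolan-2-yl)-7-hydroxy-3,5-dioxooctanoate (racemic) | COC(=O)CC(=O)CC(=O)CC(O)CC1(CCCCCCCCCCCCCCCCCCCCC)OCCO1
F5 | step 5 | methyl 2,4-dihydroxy-6-(2-oxotricosyl)benzoate | CCCCCCCCCCCCCCCCCCCCCC(=O)Cc1cc(O)cc(O)c1C(=O)OC
F6 | step 5 | 3-henicosyl-6,8-dihydroxy-1H-isochromen-1-one | O=C1OC(CCCCCCCCCCCCCCCCCCCCC)=Cc2cc(O)cc(O)c12
F7 | step 5 | 2,4-dihydroxy-6-(2-oxotricosyl)benzoic acid | CCCCCCCCCCCCCCCCCCCCCC(=O)Cc1cc(O)cc(O)c1C(=O)O
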